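**Plan**

- Cuts: the aryl ether O–CH2 bond between the coumarin 7-oxygen and the epoxide-bearing CH2; the two C–O bonds of the epoxide (back to an E-allylic alcohol); the C–OH bond at the quaternary lactone carbon (back to an exocyclic C=CH2); and, together, the lactone CH(O)–CH2 ring bond and the lactone acyl C–O bond (back to a primary homoallylic alcohol and a 2-(methoxycarbonyl)allyl carbonate).
- Enabling feature: the five-membered lactone (ring O, C=O, C(CH3)(OH), CH2, CH–O) is a hydrated α-methylene-γ-butyrolactone. Its C(CH3)(OH) carbon is a masked exocyclic methylene, and its CH–O carbon is the CH2OH carbon of a simple primary alcohol.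
- Forward order: the E-trisubstituted alkenol chain is built from 3-butyn-1-ol. The lactone ring closes first (iridium-catalysed alcohol C–H allylation with lactonisation), the epoxide second, the exo-methylene is hydrated third, and the coumarin bicycle (bought as daphnetin) is attached last through the primary C–O bond.
- Stereochemistry: the lactone CH–O centre comes from the chiral iridium catalyst acting on an achiral alcohol. The C(CH3)(OH) centre is relayed from it by anti trapping of the ring radical with O2. The (2R,3R)-epoxide comes from D-(−)-tartrate-controlled Sharpless epoxidation, and its trans geometry from the E-alkene set by syn-carboalumination.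

Key step: step 6

Assumption: in step 6 the sense of induction is set by the ligand alone; the TMBTP atropisomer that directs allylation to the Si face of the transient aldehyde (giving the 5R lactone) is used, and which antipode this is would be settled in a pilot run.

**Route**

Step 1
Reactants: 1 3-butyn-1-ol
Product: 2 tert-butyl(but-3-yn-1-yloxy)dimethylsilane
Conditions: TBSCl, imidazole, CH2Cl2, 0 °C to rt
Reagents that add atoms: tert-butyldimethylsilyl chloride, CC(C)(C)[Si](C)(C)Cl
Why: Imidazole-mediated O-silylation of a primary alcohol; the terminal alkyne is untouched and the hydroxyl is masked for the organoaluminium step.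

Step 2
Reactants: 2 tert-butyl(but-3-yn-1-yloxy)dimethylsilane
Product: 5 (2E)-5-[(tert-butyldimethylsilyl)oxy]-3-methylpent-2-en-1-ol, via alkenylalane 3 (not isolated), via lithium alanate 4 (not isolated)
Conditions: AlMe3, Cp2ZrCl2 (0.25 equiv), CH2Cl2, 0 °C to rt; volatiles removed; n-BuLi, hexane/THF, −78 °C; (CH2O)n, −78 °C to rt; aq. potassium sodium tartrate
Reagents that add atoms: trimethylaluminium, C[Al](C)C; formaldehyde (as paraformaldehyde), C=O
Why: Negishi zirconium-catalysed carboalumination adds methyl and aluminium syn across the terminal alkyne with methyl at the internal carbon, and hydroxymethylation of the derived alanate by formaldehyde proceeds with retention, so the E-trisubstituted alkene (CH3 cis to CH2OH) is fixed here.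

Step 3
Reactants: 5 (2E)-5-[(tert-butyldimethylsilyl)oxy]-3-methylpent-2-en-1-ol
Product: 6 tert-butyl({(3E)-5-[(4-methoxybenzyl)oxy]-3-methylpent-3-en-1-yl}oxy)dimethylsilane
Conditions: NaH, PMBCl, Bu4NI (cat.), THF/DMF, 0 °C to rt
Reagents that add atoms: 4-methoxybenzyl chloride, COc1ccc(CCl)cc1
Why: Williamson etherification of the allylic hydroxyl (deprotonation by NaH, iodide-catalysed alkylation); the primary silyl ether is stable and the E geometry keeps the two oxygens too far apart for silyl migration.

Step 4
Reactants: 6 tert-butyl({(3E)-5-[(4-methoxybenzyl)oxy]-3-methylpent-3-en-1-yl}oxy)dimethylsilane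
Product: 7 (3E)-5-[(4-methoxybenzyl)oxy]-3-methylpent-3-en-1-ol
Conditions: TBAF, THF, 0 °C to rt
Reagents that add atoms: none
Why: Fluoride-induced desilylation frees the homoallylic primary alcohol while the PMB ether and the alkene geometry are unaffected.

Step 5
Reactants: 8 methyl 2-(hydroxymethyl)prop-2-enoate
Product: 9 methyl 2-{[(tert-butoxycarbonyl)oxy]methyl}prop-2-enoate
Conditions: Boc2O, DMAP (cat.), CH2Cl2, 0 °C to rt
Reagents that add atoms: di-tert-butyl dicarbonate, CC(C)(C)OC(=O)OC(=O)OC(C)(C)C
Why: DMAP-catalysed acylation of the primary allylic alcohol by Boc2O, the usual way to prepare Morita–Baylis–Hillman-type tert-butyl carbonates.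

Step 6
Reactants: 7 (3E)-5-[(4-methoxybenzyl)oxy]-3-methylpent-3-en-1-ol; 9 methyl 2-{[(tert-butoxycarbonyl)oxy]methyl}prop-2-enoate
Product: 12 (5R)-5-{(2E)-4-[(4-methoxybenzyl)oxy]-2-methylbut-2-en-1-yl}-3-methylideneoxolan-2-one, via aldehyde 10 (not isolated), via hydroxy ester 11 (not isolated)
Conditions: [Ir(cod)Cl]2 (2.5 mol%), TMBTP (2,2',5,5'-tetramethyl-4,4'-bis(diphenylphosphino)-3,3'-bithiophene, single atropisomer, 5 mol%), 4-chloro-3-nitrobenzoic acid (10 mol%), Cs2CO3 (20 mol%), THF, 60 °C
Reagents that add atoms: none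
Why: The ortho-cyclometalated trivalent iridium C,O-benzoate complex formed in situ dehydrogenates primary alcohol 7 to aldehyde 10, the iridium hydride is deprotonated to monovalent iridium, and this ionises carbonate 9 (loss of CO2 and tert-butoxide) to an iridium-bound 2-(methoxycarbonyl)allyl fragment that adds to 10 through a closed chair-like transition state, joining the former CH2OH carbon to the allylic CH2 of the acrylate unit to give hydroxy ester 11. The closest known reaction type is the iridium-catalysed transfer-hydrogenative 2-(alkoxycarbonyl)allylation of primary alcohols (Krische-type carbonyl allylation from the alcohol oxidation level), which delivers α-methylene-γ-butyrolactones directly. The γ-butyrolactone ring closes by 5-exo-trig acyl substitution of the new secondary hydroxyl on the methyl ester with loss of methanol. The single new stereocentre (C5, R) is controlled by the chiral bisphosphine on iridium, which directs the allyl group to the Si face of 10; the substrate is achiral and exerts no bias. The step needs enantiofacial selectivity, and it needs C–C bond formation to outrun isomerisation of the β,γ-unsaturated aldehyde to the conjugated enal; the latter is secured because 10 exists only in catalytic amounts at the metal alongside the allyl donor, the trisubstituted alkene is too hindered to insert into the iridium hydride, and the PMB ether is a far poorer allylic leaving group than the tert-butyl carbonate of 9.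

Step 7
Reactants: 12 (5R)-5-{(2E)-4-[(4-methoxybenzyl)oxy]-2-methylbut-2-en-1-yl}-3-methylideneoxolan-2-one
Product: 13 (5R)-5-[(2E)-4-hydroxy-2-methylbut-2-en-1-yl]-3-methylideneoxolan-2-one
Conditions: DDQ, CH2Cl2/pH 7 phosphate buffer, 0 °C
Reagents that add atoms: none
Why: Oxidative PMB cleavage by DDQ (oxidation at the electron-rich benzylic position, then hydrolysis) frees the allylic alcohol; the electron-poor exo-methylene lactone is inert, and buffered water at low temperature limits over-oxidation of the liberated allylic alcohol.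

Step 8
Reactants: 13 (5R)-5-[(2E)-4-hydroxy-2-methylbut-2-en-1-yl]-3-methylideneoxolan-2-one
Product: 14 (5S)-5-{[(2R,3R)-3-(hydroxymethyl)-2-methyloxiran-2-yl]methyl}-3-methylideneoxolan-2-one
Conditions: Ti(OiPr)4 (cat.), D-(−)-diisopropyl tartrate (cat.), t-BuOOH, 4 Å MS, CH2Cl2, −20 °C
Reagents that add atoms: tert-butyl hydroperoxide, CC(C)(C)OO
Why: Sharpless asymmetric epoxidation of the E-allylic alcohol; the D-(−)-tartrate–titanium complex delivers oxygen to the alkene face that gives the (2R,3R)-epoxide (reagent control over the remote C5 centre, the same sense as geraniol with this tartrate), the trans relation of CH2OH and the lactonylmethyl group follows from the E-alkene, and the electron-poor exo-methylene is not attacked by the electrophilic oxidant.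

Step 9
Reactants: 14 (5S)-5-{[(2R,3R)-3-(hydroxymethyl)-2-methyloxiran-2-yl]methyl}-3-methylideneoxolan-2-one
Product: 16 (3R,5S)-3-hydroxy-5-{[(2R,3R)-3-(hydroxymethyl)-2-methyloxiran-2-yl]methyl}-3-methyloxolan-2-one, via hydroperoxide 15 (not isolated)
Conditions: Mn(dpm)3 (cat.), PhSiH3, O2 (1 atm), iPrOH/CH2Cl2, 0 °C to rt; then P(OEt)3
Reagents that add atoms: dioxygen, O=O
Why: Mukaiyama-type hydration by metal-hydride hydrogen-atom transfer: the manganese hydride delivers H to the CH2 terminus of the only remaining C=C, the planar tertiary α-lactonyl radical should be trapped by O2 on the face anti to the C5 substituent (OH trans to the side chain, 3R), and P(OEt)3 reduces hydroperoxide 15; epoxide and primary hydroxyl are inert under these neutral radical conditions.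

Step 10
Reactants: 17 daphnetin (7,8-dihydroxy-2H-chromen-2-one)
Product: 18 7-(benzyloxy)-8-hydroxy-2H-chromen-2-one
Conditions: BnBr (1.0 equiv), K2CO3 (1.0 equiv), DMF, rt
Reagents that add atoms: benzyl bromide, BrCc1ccccc1
Why: Williamson benzylation with one equivalent of weak base should select the 7-OH, the more acidic phenol because its phenoxide is conjugated with the pyranone carbonyl (a vinylogous carboxylate), whereas the 8-OH is less acidic and more hindered.

Step 11
Reactants: 18 7-(benzyloxy)-8-hydroxy-2H-chromen-2-one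
Product: 19 7-(benzyloxy)-8-methoxy-2H-chromen-2-one
Conditions: MeI, K2CO3, DMF, rt
Reagents that add atoms: iodomethane, CI
Why: Williamson O-methylation of the only remaining phenol.

Step 12
Reactants: 19 7-(benzyloxy)-8-methoxy-2H-chromen-2-one
Product: 20 7-hydroxy-8-methoxy-2H-chromen-2-one
Conditions: BCl3, pentamethylbenzene, CH2Cl2, −78 °C; then aqueous work-up
Reagents that add atoms: none
Why: Lewis-acid debenzylation with BCl3 and pentamethylbenzene as benzyl-cation scavenger cleaves the aryl benzyl ether at −78 °C without touching the aryl methyl ether or the coumarin C3=C4 bond, which hydrogenolysis could reduce.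

Step 13
Reactants: 16 (3R,5S)-3-hydroxy-5-{[(2R,3R)-3-(hydroxymethyl)-2-methyloxiran-2-yl]methyl}-3-methyloxolan-2-one; 20 7-hydroxy-8-methoxy-2H-chromen-2-one
Product: 21 7-{[(2R,3R)-3-{[(2S,4R)-4-hydroxy-4-methyl-5-oxooxolan-2-yl]methyl}-3-methyloxiran-2-yl]methoxy}-8-methoxy-2H-chromen-2-one (target)
Conditions: PPh3, DIAD, THF, 0 °C to rt
Reagents that add atoms: none
Why: Mitsunobu etherification: PPh3/DIAD activate only the primary hydroxyl, which is displaced at CH2 by the acidic 7-phenol (pKa about 8); the tertiary carbinol does not react, the trans OH cannot reach the epoxide, and no stereocentre is touched.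

**Compound list**

1 | 3-butyn-1-ol | C#CCCO | starting material
2 | tert-butyl(but-3-yn-1-yloxy)dimethylsilane | C#CCCO[Si](C)(C)C(C)(C)C | intermediate
3 | [(1E)-4-[(tert-butyldimethylsilyl)oxy]-2-methylbut-1-en-1-yl]dimethylalane | C/C(CCO[Si](C)(C)C(C)(C)C)=C\[Al](C)C | intermediate (not isolated)
4 | lithium butyl[(1E)-4-[(tert-butyldimethylsilyl)oxy]-2-methylbut-1-en-1-yl]dimethylalanate | C/C(CCO[Si](C)(C)C(C)(C)C)=C\[Al-](C)(C)CCCC.[Li+] | intermediate (not isolated)
5 | (2E)-5-[(tert-butyldimethylsilyl)oxy]-3-methylpent-2-en-1-ol | C/C(CCO[Si](C)(C)C(C)(C)C)=C\CO | intermediate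
6 | tert-butyl({(3E)-5-[(4-methoxybenzyl)oxy]-3-methylpent-3-en-1-yl}oxy)dimethylsilane | C/C(CCO[Si](C)(C)C(C)(C)C)=C\COCc1ccc(OC)cc1 | intermediate
7 | (3E)-5-[(4-methoxybenzyl)oxy]-3-methylpent-3-en-1-ol | C/C(CCO)=C\COCc1ccc(OC)cc1 | intermediate
8 | methyl 2-(hydroxymethyl)prop-2-enoate | C=C(CO)C(=O)OC | starting material
9 | methyl 2-{[(tert-butoxycarbonyl)oxy]methyl}prop-2-enoate | C=C(COC(=O)OC(C)(C)C)C(=O)OC | intermediate
10 | (3E)-5-[(4-methoxybenzyl)oxy]-3-methylpent-3-enal | C/C(CC=O)=C\COCc1ccc(OC)cc1 | intermediate (not isolated)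
11 | methyl (4R,6E)-4-hydroxy-8-[(4-methoxybenzyl)oxy]-6-methyl-2-methylideneoct-6-enoate | COc1ccc(COC/C=C(\C)C[C@@H](O)CC(=C)C(=O)OC)cc1 | intermediate (not isolated)
12 | (5R)-5-{(2E)-4-[(4-methoxybenzyl)oxy]-2-methylbut-2-en-1-yl}-3-methylideneoxolan-2-one | COc1ccc(COC/C=C(\C)C[C@@H]2CC(=C)C(=O)O2)cc1 | intermediate
13 | (5R)-5-[(2E)-4-hydroxy-2-methylbut-2-en-1-yl]-3-methylideneoxolan-2-one | OC/C=C(\C)C[C@@H]1CC(=C)C(=O)O1 | intermediate
14 | (5S)-5-{[(2R,3R)-3-(hydroxymethyl)-2-methyloxiran-2-yl]methyl}-3-methylideneoxolan-2-one | OC[C@H]1O[C@]1(C)C[C@@H]1CC(=C)C(=O)O1 | intermediate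
15 | (3R,5R)-3-hydroperoxy-5-{[(2R,3R)-3-(hydroxymethyl)-2-methyloxiran-2-yl]methyl}-3-methyloxolan-2-one (OOH trans to the C5 side chain) | OC[C@H]1O[C@]1(C)C[C@@H]1C[C@@](C)(OO)C(=O)O1 | intermediate (not isolated)
16 | (3R,5S)-3-hydroxy-5-{[(2R,3R)-3-(hydroxymethyl)-2-methyloxiran-2-yl]methyl}-3-methyloxolan-2-one | OC[C@H]1O[C@]1(C)C[C@@H]1C[C@@](C)(O)C(=O)O1 | intermediate
17 | daphnetin (7,8-dihydroxy-2H-chromen-2-one) | Oc1ccc2ccc(=O)oc2c1O | starting material
18 | 7-(benzyloxy)-8-hydroxy-2H-chromen-2-one | Oc1c(OCc2ccccc2)ccc2ccc(=O)oc12 | intermediate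
19 | 7-(benzyloxy)-8-methoxy-2H-chromen-2-one | COc1c(OCc2ccccc2)ccc2ccc(=O)oc12 | intermediate
20 | 7-hydroxy-8-methoxy-2H-chromen-2-one | COc1c(O)ccc2ccc(=O)oc12 | intermediate
21 | 7-{[(2R,3R)-3-{[(2S,4R)-4-hydroxy-4-methyl-5-oxooxolan-2-yl]methyl}-3-methyloxiran-2-yl]methoxy}-8-methoxy-2H-chromen-2-one | COc1c(OC[C@H]2O[C@]2(C)C[C@@H]2C[C@@](C)(O)C(=O)O2)ccc2ccc(=O)oc12 | target

**Step count**

Total: 13 steps. Longest linear sequence: 9 steps (steps 1, 2, 3, 4, 6, 7, 8, 9, 13).

**Steps most likely to fail**

Step 6. The transient β,γ-unsaturated aldehyde may drift into conjugation with the trisubstituted alkene before it is allylated, or enantiofacial control may be eroded with this branched chain. The fallback sets out from 7 and returns at 12. Alcohol 7 would be oxidised with Dess–Martin periodinane (NaHCO3, CH2Cl2, 0 °C) to aldehyde 10, used at once without chromatography. It would then undergo a chromium-catalysed asymmetric Nozaki–Hiyama–Kishi-type 2-(alkoxycarbonyl)allylation with ethyl 2-(bromomethyl)acrylate (CrCl2 (cat.), chiral oxazoline-based ligand, Mn powder, Cp2ZrCl2, THF, rt), a non-basic reaction at the aldehyde oxidation level. The resulting ethyl (4R,6E)-4-hydroxy-8-[(4-methoxybenzyl)oxy]-6-methyl-2-methylideneoct-6-enoate F1 would be lactonised with catalytic pyridinium p-toluenesulfonate in warm toluene to give 12.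

Step 9. Trapping of the planar lactone radical by O2 may show poor facial selectivity, because the controlling C5 substituent sits 1,3 to the radical centre. The fallback sets out from 12 and returns at 16; it replaces radical trapping by enolate oxidation and moves the hydroxylation ahead of the epoxidation. Conjugate reduction of the exo-methylene of 12 ([(Ph3P)CuH]6 (cat.), polymethylhydrosiloxane, toluene) would give (5S)-5-{(2E)-4-[(4-methoxybenzyl)oxy]-2-methylbut-2-en-1-yl}-3-methyloxolan-2-one F2 as a C3 epimer mixture, both epimers converging in the next step. Deprotonation with KN(SiMe3)2 (THF, −78 °C) and hydroxylation in the same flask with 2-(phenylsulfonyl)-3-phenyloxaziridine, the electrophile entering anti to the C5 substituent, would give (3R,5R)-3-hydroxy-5-{(2E)-4-[(4-methoxybenzyl)oxy]-2-methylbut-2-en-1-yl}-3-methyloxolan-2-one F3. DDQ cleavage of the PMB ether would give (3R,5R)-3-hydroxy-5-[(2E)-4-hydroxy-2-methylbut-2-en-1-yl]-3-methyloxolan-2-one F4, and Sharpless epoxidation of F4 under the conditions of step 8 would give 16.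

Step 13. The acidic phenol may open the trisubstituted epoxide, or the activated primary alcohol may be consumed without C–O bond formation at this late, convergent stage. The fallback sets out from 16 and returns at 21. Selective sulfonylation of the primary hydroxyl (TsCl, Et3N, DMAP (cat.), CH2Cl2, 0 °C; the tertiary carbinol does not react) would give [(2R,3R)-3-{[(2S,4R)-4-hydroxy-4-methyl-5-oxooxolan-2-yl]methyl}-3-methyloxiran-2-yl]methyl 4-methylbenzenesulfonate F5. Direct displacement by the phenoxide of 20 (Cs2CO3, DMF, rt) would then give 21.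

**Further compounds**

F1 | step 6 | ethyl (4R,6E)-4-hydroxy-8-[(4-methoxybenzyl)oxy]-6-methyl-2-methylideneoct-6-enoate | COc1ccc(COC/C=C(\C)C[C@@H](O)CC(=C)C(=O)OCC)cc1
F2 | step 9 | (5S)-5-{(2E)-4-[(4-methoxybenzyl)oxy]-2-methylbut-2-en-1-yl}-3-methyloxolan-2-one (C3 epimer mixture) | COc1ccc(COC/C=C(\C)C[C@@H]2CC(C)C(=O)O2)cc1
F3 | step 9 | (3R,5R)-3-hydroxy-5-{(2E)-4-[(4-methoxybenzyl)oxy]-2-methylbut-2-en-1-yl}-3-methyloxolan-2-one | COc1ccc(COC/C=C(\C)C[C@@H]2C[C@@](C)(O)C(=O)O2)cc1
F4 | step 9 | (3R,5R)-3-hydroxy-5-[(2E)-4-hydroxy-2-methylbut-2-en-1-yl]-3-methyloxolan-2-one | OC/C=C(\C)C[C@@H]1C[C@@](C)(O)C(=O)O1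
F5 | step 13 | [(2R,3R)-3-{[(2S,4R)-4-hydroxy-4-methyl-5-oxooxolan-2-yl]methyl}-3-methyloxiran-2-yl]methyl 4-methylbenzenesulfonate | Cc1ccc(S(=O)(=O)OC[C@H]2O[C@]2(C)C[C@@H]2C[C@@](C)(O)C(=O)O2)cc1
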